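The bond on which everything rests joins C6 of the 1,2-dioxane to the first CH2 of the ethylene linker to the cyclohexenone. C6 is ketal-level, and the key step exploits this by making it the internal carbon of a methylidene. A Negishi coupling joins the zinc reagent of a 3-(2-iodoethyl)cyclohexenone to a 2-bromoalkene that carries a trans-β-lactone holding both side-chain stereocentres. Ozonolysis in methanol then turns that same carbon into a hydroperoxy ketal, whose anion opens the lactone at C4 with inversion, closing the dioxane and freeing the carboxylate. The C6 methyl enters last, axially, on the cyclic peroxycarbenium ion.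

Key step: step 9

Remark: 2 and 4 are racemic, 6 is an E/Z mixture and the ketal carbon of 19, 20 and 21 forms as both epimers (none of these elements reaches 23); the quinidine-derived catalyst of step 7 is assumed to give the (4R)-lactone, its quinine-derived pseudoenantiomer giving the antipode; C3–C6 refer to the 1,2-dioxane ring.

Step 1
Reactants: 1 4,4-dimethylcyclohexane-1,3-dione
Product: 2 2,4,4-trimethylcyclohexane-1,3-dione
Conditions: MeI, K2CO3, acetone, reflux
Reagents that add atoms: iodomethane (CI)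
Why: Enolate C-alkylation of a cyclic 1,3-dione at the doubly activated C2.

Step 2
Reactants: 2 2,4,4-trimethylcyclohexane-1,3-dione
Product: 3 3-(2-methylpropoxy)-2,6,6-trimethylcyclohex-2-en-1-one
Conditions: i-BuOH, TsOH (cat.), toluene, reflux, Dean–Stark
Reagents that add atoms: 2-methylpropan-1-ol (CC(C)CO)
Why: Acid-catalysed vinylogous ester formation, in which the alcohol attacks the carbonyl remote from the gem-dimethyl carbon so that the remaining ketone sits next to it.

Step 3
Reactants: 3 3-(2-methylpropoxy)-2,6,6-trimethylcyclohex-2-en-1-one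
Product: 5 2,4,4-trimethyl-3-vinylcyclohex-2-en-1-one, via carbinol 4 (not isolated)
Conditions: CH2=CHMgBr, CeCl3, THF, −78 to 0 °C; then 1 M HCl
Reagents that add atoms: vinylmagnesium bromide (C=C[Mg]Br)
Why: Stork–Danheiser sequence, in which 1,2-addition to the vinylogous ester carbonyl and acid hydrolysis with transposition place the vinyl group on the enone β-carbon next to the gem-dimethyl carbon.

Step 4
Reactants: 5 2,4,4-trimethyl-3-vinylcyclohex-2-en-1-one
Product: 7 3-(2-iodoethyl)-2,4,4-trimethylcyclohex-2-en-1-one, via silyl dienol ether 6 (not isolated)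
Conditions: TMSCl, NaI, MeCN, −20 to 0 °C; then H2O
Reagents that add atoms: sodium iodide ([Na+].[I-])
Why: Vinylogous (1,6) conjugate hydroiodination by iodotrimethylsilane made in the flask, in which iodide attacks the unhindered vinyl terminus because the β-carbon is fully substituted, and hydrolysis of the silyl dienol ether should return the conjugated enone.

Step 5
Reactants: 8 tert-butyl acetate; 9 2,3-dibromoprop-1-ene
Product: 11 tert-butyl 4-bromopent-4-enoate, via lithium enolate 10 (not isolated)
Conditions: LDA, THF, −78 °C; then 9, −78 to 0 °C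
Reagents that add atoms: none
Why: Ester enolate alkylation at the allylic bromide (SN2), the vinylic bromide being inert.

Step 6
Reactants: 11 tert-butyl 4-bromopent-4-enoate
Product: 12 4-bromopent-4-enal
Conditions: DIBAL-H, CH2Cl2, −78 °C
Reagents that add atoms: none
Why: Partial reduction of the ester through a tetrahedral aluminate that is stable at low temperature (ester-to-aldehyde reduction).

Step 7
Reactants: 12 4-bromopent-4-enal
Product: 13 (4R)-4-(3-bromobut-3-en-1-yl)oxetan-2-one
Conditions: AcCl, i-Pr2NEt, O-trimethylsilylquinidine (10 mol %), LiClO4, Et2O/CH2Cl2, −78 °C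
Reagents that add atoms: acetyl chloride (CC(Cl)=O)
Why: Cinchona alkaloid/LiClO4-catalysed acyl halide–aldehyde cyclocondensation (formal [2+2] of ketene with the aldehyde), in which the chiral ammonium enolate selects the aldehyde face and so sets C4 under catalyst control.

Step 8
Reactants: 13 (4R)-4-(3-bromobut-3-en-1-yl)oxetan-2-one
Product: 15 (3R,4R)-4-(3-bromobut-3-en-1-yl)-3-methyloxetan-2-one, via lactone enolate 14 (not isolated)
Conditions: LDA, THF, −78 °C; then MeI, −78 °C
Reagents that add atoms: iodomethane (CI)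
Why: Alkylation of the planar β-lactone enolate anti to the C4 substituent, so the new C3 methyl should be trans (3R) under control of C4.

Step 9
Reactants: 7 3-(2-iodoethyl)-2,4,4-trimethylcyclohex-2-en-1-one; 15 (3R,4R)-4-(3-bromobut-3-en-1-yl)-3-methyloxetan-2-one
Product: 17 (3R,4R)-3-methyl-4-[3-methylidene-5-(2,6,6-trimethyl-3-oxocyclohex-1-en-1-yl)pentyl]oxetan-2-one, via alkylzinc iodide 16 (not isolated)
Conditions: Zn dust, LiCl, THF, 40 °C; then 15, Pd(OAc)2 (2 mol %), SPhos, THF, 25 °C
Reagents that add atoms: none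
Why: Zinc inserts into the primary C–I bond of 7 to give alkylzinc 16; zerovalent palladium adds oxidatively to the alkenyl C–Br bond of 15, and transmetalation then reductive elimination form the C(sp3)–C(sp2) bond between the linker CH2 and the future C6. This is a Negishi alkyl–alkenyl cross-coupling, a known reaction type. The step closes no ring and creates no stereocentre, and the two lactone stereocentres are spectators. It needs chemoselectivity for the C–Br bond over the strained lactone and the enone, and reductive elimination faster than β-hydride elimination; the low nucleophilicity of the organozinc toward acyl groups and the bulky biarylphosphine should secure both. The methylidene carbon so formed is the latent ketal carbon C6.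

Step 10
Reactants: 17 (3R,4R)-3-methyl-4-[3-methylidene-5-(2,6,6-trimethyl-3-oxocyclohex-1-en-1-yl)pentyl]oxetan-2-one
Product: 19 (3R,4R)-4-[3-hydroperoxy-3-methoxy-5-(2,6,6-trimethyl-3-oxocyclohex-1-en-1-yl)pentyl]-3-methyloxetan-2-one, via carbonyl oxide 18 (not isolated)
Conditions: O3, CH2Cl2/MeOH 4:1, −78 °C, Sudan Red 7B end-point; N2 purge, no reductant
Reagents that add atoms: ozone ([O-][O+]=O); methanol (CO)
Why: Ozonolysis with Criegee cleavage to the ketone oxide, which methanol traps as the α-methoxy hydroperoxide; the electron-rich 1,1-dialkyl alkene should react far faster than the acyl-deactivated tetrasubstituted enone alkene.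

Step 11
Reactants: 19 (3R,4R)-4-[3-hydroperoxy-3-methoxy-5-(2,6,6-trimethyl-3-oxocyclohex-1-en-1-yl)pentyl]-3-methyloxetan-2-one
Product: 21 methyl (2R)-2-{(3S)-6-methoxy-6-[2-(2,6,6-trimethyl-3-oxocyclohex-1-en-1-yl)ethyl]-1,2-dioxan-3-yl}propanoate, via potassium carboxylate 20 (not isolated)
Conditions: KOtBu (1.0 equiv), 18-crown-6, THF, 0 °C; then MeI, 25 °C
Reagents that add atoms: iodomethane (CI)
Why: Proposed new method: the hydroperoxide anion of 19 attacks lactone C4 in a 6-exo-tet SN2 displacement (alkyl–oxygen cleavage driven by ring strain with carboxylate as leaving group, whereas attack at the acyl carbon would need an 8-membered transition state), so inversion there sets dioxane C3 as S with C2′ untouched, and the carboxylate is O-methylated in the same flask; the closest known reactions are the base-mediated intramolecular alkylation of hydroperoxy ketals by secondary sulfonates and the SN2 opening of β-lactones at C4 by tethered oxygen nucleophiles.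

Step 12
Reactants: 21 methyl (2R)-2-{(3S)-6-methoxy-6-[2-(2,6,6-trimethyl-3-oxocyclohex-1-en-1-yl)ethyl]-1,2-dioxan-3-yl}propanoate
Product: 23 methyl diacarnoate A, via peroxycarbenium triflate 22 (not isolated)
Conditions: Me3Al (3 equiv), TMSOTf (1.2 equiv), CH2Cl2, −78 °C
Reagents that add atoms: trimethylaluminium (C[Al](C)C)
Why: Proposed new method: TMSOTf removes the methoxy group to give the cyclic peroxycarbenium ion 22 (both ketal epimers converge), and methyl is transferred from aluminium along the axial trajectory of the half-chair that keeps the C3 substituent pseudoequatorial (chair-like transition state, stereoelectronic control), so the new methyl should be cis to the C3 side chain and C6 R; the closest known reactions are the Lewis-acid substitution of cyclic peroxyketals by allylsilanes and silyl enol ethers through peroxycarbenium ions and the C-methylation of cyclic oxocarbenium ions by Me3Al next to a trioxane peroxide.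

Compound list

1 | 4,4-dimethylcyclohexane-1,3-dione | O=C1CC(=O)C(C)(C)CC1 | starting material
2 | 2,4,4-trimethylcyclohexane-1,3-dione (racemic, enolisable C2) | CC1C(=O)CCC(C)(C)C1=O | intermediate
3 | 3-(2-methylpropoxy)-2,6,6-trimethylcyclohex-2-en-1-one | CC(C)COC1=C(C)C(=O)C(C)(C)CC1 | intermediate
4 | 3-(2-methylpropoxy)-2,6,6-trimethyl-1-vinylcyclohex-2-en-1-ol (racemic) | C=CC1(O)C(C)=C(OCC(C)C)CCC1(C)C | intermediate
5 | 2,4,4-trimethyl-3-vinylcyclohex-2-en-1-one | C=CC1=C(C)C(=O)CCC1(C)C | intermediate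
6 | {[3-(2-iodoethylidene)-2,4,4-trimethylcyclohex-1-en-1-yl]oxy}trimethylsilane (E/Z mixture) | C[Si](C)(C)OC1=C(C)C(=CCI)C(C)(C)CC1 | intermediate
7 | 3-(2-iodoethyl)-2,4,4-trimethylcyclohex-2-en-1-one | ICCC1=C(C)C(=O)CCC1(C)C | intermediate
8 | tert-butyl acetate | CC(=O)OC(C)(C)C | starting material
9 | 2,3-dibromoprop-1-ene | C=C(Br)CBr | starting material
10 | lithium 1-tert-butoxyethen-1-olate | [Li]OC(=C)OC(C)(C)C | intermediate
11 | tert-butyl 4-bromopent-4-enoate | C=C(Br)CCC(=O)OC(C)(C)C | intermediate
12 | 4-bromopent-4-enal | C=C(Br)CCC=O | intermediate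
13 | (4R)-4-(3-bromobut-3-en-1-yl)oxetan-2-one | O=C1C[C@@H](CCC(Br)=C)O1 | intermediate
14 | lithium (4R)-4-(3-bromobut-3-en-1-yl)-4H-oxet-2-olate | [Li]OC1=C[C@@H](CCC(Br)=C)O1 | intermediate
15 | (3R,4R)-4-(3-bromobut-3-en-1-yl)-3-methyloxetan-2-one (trans) | O=C1[C@H](C)[C@@H](CCC(Br)=C)O1 | intermediate
16 | iodo[2-(2,6,6-trimethyl-3-oxocyclohex-1-en-1-yl)ethyl]zinc | I[Zn]CCC1=C(C)C(=O)CCC1(C)C | intermediate
17 | (3R,4R)-3-methyl-4-[3-methylidene-5-(2,6,6-trimethyl-3-oxocyclohex-1-en-1-yl)pentyl]oxetan-2-one | O=C1[C@H](C)[C@@H](CCC(=C)CCC2=C(C)C(=O)CCC2(C)C)O1 | intermediate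
18 | carbonyl oxide of the ketone derived from 17 (lactone 3R,4R) | O=C1[C@H](C)[C@@H](CCC(=[O+][O-])CCC2=C(C)C(=O)CCC2(C)C)O1 | intermediate
19 | (3R,4R)-4-[3-hydroperoxy-3-methoxy-5-(2,6,6-trimethyl-3-oxocyclohex-1-en-1-yl)pentyl]-3-methyloxetan-2-one (both ketal epimers) | O=C1[C@H](C)[C@@H](CCC(OC)(OO)CCC2=C(C)C(=O)CCC2(C)C)O1 | intermediate
20 | potassium (2R)-2-{(3S)-6-methoxy-6-[2-(2,6,6-trimethyl-3-oxocyclohex-1-en-1-yl)ethyl]-1,2-dioxan-3-yl}propanoate (both C6 epimers) | [K+].[O-]C(=O)[C@H](C)[C@@H]1CCC(OC)(CCC2=C(C)C(=O)CCC2(C)C)OO1 | intermediate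
21 | methyl (2R)-2-{(3S)-6-methoxy-6-[2-(2,6,6-trimethyl-3-oxocyclohex-1-en-1-yl)ethyl]-1,2-dioxan-3-yl}propanoate (both C6 epimers) | COC(=O)[C@H](C)[C@@H]1CCC(OC)(CCC2=C(C)C(=O)CCC2(C)C)OO1 | intermediate
22 | (6S)-6-[(2R)-1-methoxy-1-oxopropan-2-yl]-3-[2-(2,6,6-trimethyl-3-oxocyclohex-1-en-1-yl)ethyl]-5,6-dihydro-4H-1,2-dioxin-2-ium trifluoromethanesulfonate | COC(=O)[C@H](C)[C@@H]1CCC(CCC2=C(C)C(=O)CCC2(C)C)=[O+]O1.[O-]S(=O)(=O)C(F)(F)F | intermediate
23 | methyl diacarnoate A, methyl (2R)-2-{(3S,6R)-6-methyl-6-[2-(2,6,6-trimethyl-3-oxocyclohex-1-en-1-yl)ethyl]-1,2-dioxan-3-yl}propanoate | COC(=O)[C@H](C)[C@@H]1CC[C@@](C)(CCC2=C(C)C(=O)CCC2(C)C)OO1 | target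

Total step count: 12. Longest linear sequence: 8 steps (steps 5–8 then 9–12; the branch 1–4 then 9–12 is equally long).

Steps most likely to fail

Step 11 (Proposed new method). The hydroperoxide anion or the alkoxide base may attack the lactone carbonyl, or the hydroperoxy lactone may oligomerise, instead of displacing at C4. The fallback uses the known alkylation of a hydroperoxy ketal by a secondary sulfonate; it sets out from 15 and returns at 21. Lactone 15 is reduced with LiBH4 to the (2S,3R)-diol F1. The primary hydroxyl is silylated (TBSCl, imidazole) to give the silyl ether F2, and the secondary one is mesylated (MsCl, Et3N) to give the mesylate F3. Negishi coupling with 16 as in step 9 should give the coupled mesylate F4, and ozonolysis in methanol as in step 10 the hydroperoxy ketal F5. KOtBu/18-crown-6 should then close the ring by displacement of the mesylate with inversion to give the dioxane silyl ether F6. HF·pyridine frees the alcohol F7, TEMPO/PhI(OAc)2 in MeCN/H2O gives the acid F8, and TMSCHN2 gives 21.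

Step 12 (Proposed new method). Methyl may be transferred to the O–O bond or to the carbonyl groups, the cation may lose a proton to an enol peroxide, or facial control may be lost. The fallback uses known chemistry only; it sets out from 15, passes through the diol F1, the silyl ether F2, the mesylate F3 and the coupled mesylate F4 as in the fallback above, and returns at 23. Isayama–Mukaiyama hydroperoxysilylation of the coupled mesylate F4 (bis(2,2,6,6-tetramethylheptane-3,5-dionato)cobalt, Co(thd)2, with O2 and Et3SiH) places the methyl (from the methylidene carbon) and a tertiary silyl peroxide on C6 without facial control, giving the triethylsilyl peroxide F9 as both C6 epimers. TBAF removes both silyl groups to give the hydroperoxy alcohol F10, and KOtBu/18-crown-6 closes the dioxane at the mesylate with inversion at C3. The 6R epimer, the dioxane alcohol F11, is separated by chromatography, oxidised (TEMPO/PhI(OAc)2) to the acid F12 and esterified (TMSCHN2) to 23.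

Step 9 (key step). Iodide or zinc halide may open the strained lactone, the zinc reagent may be protonated, or β-hydride elimination may outrun reductive elimination. The fallback is a nickel-catalysed reductive cross-electrophile coupling of iodide 7 with bromide 15 (NiBr2(dme), 4,4′-di-tert-butyl-2,2′-bipyridine, Mn powder, DMA, 25 °C). It needs no preformed organozinc and no zinc halide, sets out from 7 and 15, returns at 17 and makes no new compound: F0.

Further compounds

F1 | step 11 | (2S,3R)-6-bromo-2-methylhept-6-ene-1,3-diol | OC[C@H](C)[C@@H](CCC(Br)=C)O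
F2 | step 11 | (2S,3R)-6-bromo-1-[(tert-butyldimethylsilyl)oxy]-2-methylhept-6-en-3-ol | CC(C)(C)[Si](C)(C)OC[C@H](C)[C@@H](CCC(Br)=C)O
F3 | step 11 | (2S,3R)-6-bromo-1-[(tert-butyldimethylsilyl)oxy]-2-methylhept-6-en-3-yl methanesulfonate | CC(C)(C)[Si](C)(C)OC[C@H](C)[C@@H](CCC(Br)=C)OS(C)(=O)=O
F4 | step 11 | (2S,3R)-1-[(tert-butyldimethylsilyl)oxy]-2-methyl-6-methylidene-8-(2,6,6-trimethyl-3-oxocyclohex-1-en-1-yl)octan-3-yl methanesulfonate | CC(C)(C)[Si](C)(C)OC[C@H](C)[C@@H](CCC(=C)CCC1=C(C)C(=O)CCC1(C)C)OS(C)(=O)=O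
F5 | step 11 | (2S,3R)-1-[(tert-butyldimethylsilyl)oxy]-6-hydroperoxy-6-methoxy-2-methyl-8-(2,6,6-trimethyl-3-oxocyclohex-1-en-1-yl)octan-3-yl methanesulfonate (both C6 epimers) | CC(C)(C)[Si](C)(C)OC[C@H](C)[C@@H](CCC(OC)(OO)CCC1=C(C)C(=O)CCC1(C)C)OS(C)(=O)=O
F6 | step 11 | tert-butyl{(2S)-2-[(3S)-6-methoxy-6-[2-(2,6,6-trimethyl-3-oxocyclohex-1-en-1-yl)ethyl]-1,2-dioxan-3-yl]propoxy}dimethylsilane (both C6 epimers) | CC(C)(C)[Si](C)(C)OC[C@H](C)[C@@H]1CCC(OC)(CCC2=C(C)C(=O)CCC2(C)C)OO1
F7 | step 11 | (2S)-2-{(3S)-6-methoxy-6-[2-(2,6,6-trimethyl-3-oxocyclohex-1-en-1-yl)ethyl]-1,2-dioxan-3-yl}propan-1-ol (both C6 epimers) | OC[C@H](C)[C@@H]1CCC(OC)(CCC2=C(C)C(=O)CCC2(C)C)OO1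
F8 | step 11 | (2R)-2-{(3S)-6-methoxy-6-[2-(2,6,6-trimethyl-3-oxocyclohex-1-en-1-yl)ethyl]-1,2-dioxan-3-yl}propanoic acid (both C6 epimers) | OC(=O)[C@H](C)[C@@H]1CCC(OC)(CCC2=C(C)C(=O)CCC2(C)C)OO1
F9 | step 12 | (2S,3R)-1-[(tert-butyldimethylsilyl)oxy]-2,6-dimethyl-6-[(triethylsilyl)peroxy]-8-(2,6,6-trimethyl-3-oxocyclohex-1-en-1-yl)octan-3-yl methanesulfonate (both C6 epimers) | CC(C)(C)[Si](C)(C)OC[C@H](C)[C@@H](CCC(C)(OO[Si](CC)(CC)CC)CCC1=C(C)C(=O)CCC1(C)C)OS(C)(=O)=O
F10 | step 12 | (2S,3R)-6-hydroperoxy-1-hydroxy-2,6-dimethyl-8-(2,6,6-trimethyl-3-oxocyclohex-1-en-1-yl)octan-3-yl methanesulfonate (both C6 epimers) | OC[C@H](C)[C@@H](CCC(C)(OO)CCC1=C(C)C(=O)CCC1(C)C)OS(C)(=O)=O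
F11 | step 12 | (2S)-2-{(3S,6R)-6-methyl-6-[2-(2,6,6-trimethyl-3-oxocyclohex-1-en-1-yl)ethyl]-1,2-dioxan-3-yl}propan-1-ol | OC[C@H](C)[C@@H]1CC[C@@](C)(CCC2=C(C)C(=O)CCC2(C)C)OO1
F12 | step 12 | (2R)-2-{(3S,6R)-6-methyl-6-[2-(2,6,6-trimethyl-3-oxocyclohex-1-en-1-yl)ethyl]-1,2-dioxan-3-yl}propanoic acid | OC(=O)[C@H](C)[C@@H]1CC[C@@](C)(CCC2=C(C)C(=O)CCC2(C)C)OO1
F0 | step 9 | none | none
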